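## Retrosynthetic overview

1. Target ⇐ end-game on ring A of a spiro β-acetoxy ketone: C=O → C=CH2, allylic oxidation of the neighbouring CH2, dehydrogenation to the cross-conjugated dienone.
2. trans-Br/Cl of ring B ⇐ hydroxyl-directed bromochlorination of the trisubstituted ring B alkene (Cl cis-1,3 to OH, Br trans).
3. Spiro centre and CH–O ⇐ semipinacol ring expansion of a 2,3-epoxy alcohol (cyclopentanol → cyclohexanone), the key step; oxirane configuration from an asymmetric epoxidation.
4. Cyclohexa-1,4-dienyl carbinol ⇐ cobalt-catalysed [4+2] of isoprene with a tertiary propargylic alcohol ⇐ ethynyl Grignard + 2,2-dimethylcyclopentanone.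
5. Ring order: ring B (as a cyclohexadiene) first; ring A second, grown from the cyclopentane by the ring expansion; ring A unsaturation last.

Assumption: the target is taken exactly as drawn, i.e. (1S,3R,4R,6R) in spiro[5.5]undecane numbering; ring A is the gem-dimethyl dienone ring, ring B the halogenated ring.

## Route

Step 1
Reactants: 1 2,2-dimethylcyclopentan-1-one; 2 ethynylmagnesium bromide
Product: 3 1-ethynyl-2,2-dimethylcyclopentan-1-ol (racemic)
Conditions: CeCl3, THF, −78 → 0 °C; aq. NH4Cl
Reagents that add atoms: none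
Why: 1,2-addition of an alkynyl Grignard reagent, run as the organocerium variant to suppress enolisation of the hindered ketone; the carbinol centre is racemic here.

Step 2
Reactants: 3 1-ethynyl-2,2-dimethylcyclopentan-1-ol; 4 isoprene
Product: 5 2,2-dimethyl-1-(4-methylcyclohexa-1,4-dien-1-yl)cyclopentan-1-ol (racemic)
Conditions: CoBr2(dppe) (5 mol%; dppe = Ph2PCH2CH2PPh2), ZnI2 (10 mol%), Zn (10 mol%), CH2Cl2, 25 °C
Reagents that add atoms: none
Why: cobalt-catalysed formal [4+2] cycloaddition of a terminal alkyne with a 1,3-diene (neutral Diels–Alder reaction), which with the dppe ligand gives the 1,4-disubstituted cyclohexa-1,4-diene and forms no stereocentre.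

Step 3
Reactants: 5 2,2-dimethyl-1-(4-methylcyclohexa-1,4-dien-1-yl)cyclopentan-1-ol
Product: 6 (1S)-2,2-dimethyl-1-[(1R,6S)-4-methyl-7-oxabicyclo[4.1.0]hept-3-en-1-yl]cyclopentan-1-ol
Conditions: Hf(OtBu)4 (10 mol%), C2-symmetric bis-hydroxamic acid ligand from trans-cyclohexane-1,2-diamine (12 mol%; the enantiomer that gives the (1R,6S)-oxirane), cumene hydroperoxide (0.55 equiv), toluene, 0 °C, to about 50% conversion; (R)-5 recovered
Reagents that add atoms: cumene hydroperoxide, CC(C)(OO)c1ccccc1
Why: Proposed new method: catalytic asymmetric epoxidation of a racemic, stereogenic tertiary allylic alcohol run as a kinetic resolution — the hafnium alkoxide of (S)-5 is epoxidised inside the chiral bis-hydroxamate pocket on the alkene face syn to the C–O bond, with the CMe2 arm anti to the metal, which sets the (1R,6S)-oxirane and leaves the remote alkene and (R)-5 untouched (the carbinol centre is erased in step 4, so any (R)-5 epoxidised on the same face only adds yield; the first run shows which ligand enantiomer delivers the drawn oxirane); the closest known reactions are hafnium- and vanadium-bis-hydroxamate epoxidations of achiral tertiary allylic alcohols and the Sharpless kinetic resolution of secondary allylic alcohols.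

Step 4
Reactants: 6 (1S)-2,2-dimethyl-1-[(1R,6S)-4-methyl-7-oxabicyclo[4.1.0]hept-3-en-1-yl]cyclopentan-1-ol
Product: 7 (6S,11S)-11-hydroxy-5,5,9-trimethylspiro[5.5]undec-8-en-1-one
Conditions: BF3·OEt2 (1.1 equiv), CH2Cl2, −78 °C
Reagents that add atoms: none
Why: Lewis-acid semipinacol rearrangement of a 2,3-epoxy alcohol with ring expansion: the oxirane opens at its tertiary carbon while the antiperiplanar, more substituted CMe2 carbon migrates with inversion, so the spiro centre is set with CMe2 trans and the new C=O carbon cis to the oxygen that stays behind as the secondary alcohol.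

Step 5
Reactants: 7 (6S,11S)-11-hydroxy-5,5,9-trimethylspiro[5.5]undec-8-en-1-one
Product: 8 (6S,7S,9R,10R)-10-bromo-9-chloro-7-hydroxy-5,5,9-trimethylspiro[5.5]undecan-1-one
Conditions: ClTi(OiPr)3 (1.1 equiv), NBS (1.05 equiv), hexanes–CH2Cl2, −20 °C
Reagents that add atoms: N-bromosuccinimide, O=C1CCC(=O)N1Br; chlorotitanium triisopropoxide, CC(C)O[Ti](Cl)(OC(C)C)OC(C)C
Why: Proposed new method: hydroxyl-directed bromochlorination of a cyclic homoallylic alcohol — the titanium alkoxide of the ring B hydroxyl carries the only reactive chloride, NBS forms the bromonium ion reversibly on both faces, and only the bromonium anti to the axial O–Ti can be opened through a six-membered transition state at the near, tertiary alkene carbon, so chlorine enters cis-1,3 to the oxygen (Markovnikov) and bromine trans to it, setting both halogen-bearing centres (free chloride, which would open the other bromonium, is absent in hexane); the closest known reaction is the titanium-mediated bromochlorination of allylic alcohols, where chloride is likewise delivered 1,3 to the oxygen.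

Step 6
Reactants: 8 (6S,7S,9R,10R)-10-bromo-9-chloro-7-hydroxy-5,5,9-trimethylspiro[5.5]undecan-1-one
Product: 9 (1S,3R,4R,6S)-4-bromo-3-chloro-3,7,7-trimethyl-11-oxospiro[5.5]undecan-1-yl acetate
Conditions: Ac2O, DMAP (cat.), pyridine, CH2Cl2, 0 → 25 °C
Reagents that add atoms: acetic anhydride, CC(=O)OC(C)=O
Why: DMAP-catalysed O-acylation of the secondary alcohol; the carbon between carbonyl and acetoxy carbon is quaternary, so no elimination is possible and no stereocentre changes.

Step 7
Reactants: 9 (1S,3R,4R,6S)-4-bromo-3-chloro-3,7,7-trimethyl-11-oxospiro[5.5]undecan-1-yl acetate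
Product: 10 (1S,3R,4R,6R)-4-bromo-3-chloro-3,7,7-trimethyl-11-methylidenespiro[5.5]undecan-1-yl acetate
Conditions: Cp2Ti(μ-Cl)(μ-CH2)AlMe2 (Tebbe reagent, 1.3 equiv), pyridine (cat.), THF–toluene, −40 → 0 °C
Reagents that add atoms: Tebbe reagent, C[Al-]1(C)C[Ti]([Cl+]1)(C2C=CC=C2)C3C=CC=C3
Why: Tebbe methylenation (titanium carbenoid olefination) converts hindered ketones without base and faster than esters, so the acetate and both halides survive.

Step 8
Reactants: 10 (1S,3R,4R,6R)-4-bromo-3-chloro-3,7,7-trimethyl-11-methylidenespiro[5.5]undecan-1-yl acetate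
Product: 11 (1S,3R,4R,6R)-4-bromo-3-chloro-10-hydroxy-3,7,7-trimethyl-11-methylidenespiro[5.5]undecan-1-yl acetate (both C-10 epimers)
Conditions: SeO2 (0.5 equiv), t-BuOOH, CH2Cl2, 25 °C
Reagents that add atoms: selenium dioxide, O=[Se]=O (oxygen carrier, reoxidised by tert-butyl hydroperoxide, CC(C)(C)OO)
Why: SeO2 allylic oxidation (ene reaction, then [2,3]-shift) can only occur at the single allylic CH2 next to the exocyclic alkene, and the new carbinol centre is removed in step 9.

Step 9
Reactants: 11 (1S,3R,4R,6R)-4-bromo-3-chloro-10-hydroxy-3,7,7-trimethyl-11-methylidenespiro[5.5]undecan-1-yl acetate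
Product: 13 (1S,3R,4R,6R)-4-bromo-3-chloro-3,7,7-trimethyl-11-methylidene-10-oxospiro[5.5]undec-8-en-1-yl acetate (target), via methylene ketone 12 (not isolated)
Conditions: IBX (4 equiv), DMSO–fluorobenzene, 25 → 70 °C
Reagents that add atoms: none
Why: IBX oxidation of the allylic alcohol to the α-methylene ketone, followed in the same flask by IBX dehydrogenation through the only available enol, gives the cross-conjugated dienone without touching the stereocentres.

## Compound list

1 | 2,2-dimethylcyclopentan-1-one | CC1(C)CCCC1=O | starting material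
2 | ethynylmagnesium bromide | C#C[Mg]Br | starting material
3 | 1-ethynyl-2,2-dimethylcyclopentan-1-ol (racemic) | C#CC1(O)CCCC1(C)C | intermediate
4 | isoprene (2-methylbuta-1,3-diene) | CC(=C)C=C | starting material
5 | 2,2-dimethyl-1-(4-methylcyclohexa-1,4-dien-1-yl)cyclopentan-1-ol (racemic) | CC1=CCC(=CC1)C1(O)CCCC1(C)C | intermediate
6 | (1S)-2,2-dimethyl-1-[(1R,6S)-4-methyl-7-oxabicyclo[4.1.0]hept-3-en-1-yl]cyclopentan-1-ol | O[C@]3(CCCC3(C)C)[C@@]12CC=C(C)C[C@@H]1O2 | intermediate
7 | (6S,11S)-11-hydroxy-5,5,9-trimethylspiro[5.5]undec-8-en-1-one | O=C1CCCC(C)(C)[C@]12CC=C(C)C[C@@H]2O | intermediate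
8 | (6S,7S,9R,10R)-10-bromo-9-chloro-7-hydroxy-5,5,9-trimethylspiro[5.5]undecan-1-one | O=C1CCCC(C)(C)[C@]12C[C@@H](Br)[C@](C)(Cl)C[C@@H]2O | intermediate
9 | (1S,3R,4R,6S)-4-bromo-3-chloro-3,7,7-trimethyl-11-oxospiro[5.5]undecan-1-yl acetate | O=C1CCCC(C)(C)[C@]12C[C@@H](Br)[C@](C)(Cl)C[C@@H]2OC(C)=O | intermediate
10 | (1S,3R,4R,6R)-4-bromo-3-chloro-3,7,7-trimethyl-11-methylidenespiro[5.5]undecan-1-yl acetate | C=C1CCCC(C)(C)[C@]12C[C@@H](Br)[C@](C)(Cl)C[C@@H]2OC(C)=O | intermediate
11 | (1S,3R,4R,6R)-4-bromo-3-chloro-10-hydroxy-3,7,7-trimethyl-11-methylidenespiro[5.5]undecan-1-yl acetate (both C-10 epimers) | C=C1C(O)CCC(C)(C)[C@]12C[C@@H](Br)[C@](C)(Cl)C[C@@H]2OC(C)=O | intermediate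
12 | (1S,3R,4R,6R)-4-bromo-3-chloro-3,7,7-trimethyl-11-methylidene-10-oxospiro[5.5]undecan-1-yl acetate | C=C1C(=O)CCC(C)(C)[C@]12C[C@@H](Br)[C@](C)(Cl)C[C@@H]2OC(C)=O | intermediate (not isolated)
13 | (1S,3R,4R,6R)-4-bromo-3-chloro-3,7,7-trimethyl-11-methylidene-10-oxospiro[5.5]undec-8-en-1-yl acetate | C=C1C(=O)C=CC(C)(C)[C@]12C[C@@H](Br)[C@](C)(Cl)C[C@@H]2OC(C)=O | target

## Step count and risks

Total step count: 9. Longest linear sequence: 9 steps (1 → 13). Step 3 is a resolution, so its yield is capped near 50% unless the slow enantiomer also reacts on the same face.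

Steps most likely to fail:

**Step 5 (new).** Risks are bromoetherification to a 7-oxabicyclo[2.2.1]heptane, or undirected opening giving the diastereomer with bromine cis to the hydroxyl, because the reactive chair needs the C–O bond and the CMe2 carbon axial. The fallback uses known chemistry, sets out from 7 and comes back at 9. VO(acac)2/t-BuOOH (CH2Cl2, 0 °C) epoxidises 7 under direction of the homoallylic hydroxyl to the cis-epoxy alcohol (6S,7S,9R,10S)-9,10-epoxy-7-hydroxy-5,5,9-trimethylspiro[5.5]undecan-1-one F6. Li2NiBr4 (THF, 25 °C) opens the oxirane by SN2 attack of bromide at the secondary carbon to (6S,7S,9R,10R)-10-bromo-7,9-dihydroxy-5,5,9-trimethylspiro[5.5]undecan-1-one F7. Ac2O/pyridine acetylates only the secondary hydroxyl to (1S,3R,4R,6S)-4-bromo-3-hydroxy-3,7,7-trimethyl-11-oxospiro[5.5]undecan-1-yl acetate F8. SOCl2 (CH2Cl2, 0 °C) then exchanges the tertiary hydroxyl for chloride with retention, because the trans bromine closes to a bromonium ion that chloride reopens at the tertiary carbon, and this gives 9. The detour costs two extra steps.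

**Step 3 (new).** Risks are a low selectivity factor for this hindered tertiary carbinol and some epoxidation of the remote alkene. The fallback uses known chemistry, sets out from 3 and comes back at 6. Racemic 3 is treated with (S)-1-phenylethyl isocyanate (CuCl cat., DMF), and the diastereomer (1S)-1-ethynyl-2,2-dimethylcyclopentyl N-[(1S)-1-phenylethyl]carbamate F1 is separated by crystallisation or chromatography. LiAlH4 (THF) releases (1S)-1-ethynyl-2,2-dimethylcyclopentan-1-ol F2. The cycloaddition of step 2 gives (1S)-2,2-dimethyl-1-(4-methylcyclohexa-1,4-dien-1-yl)cyclopentan-1-ol F3. Achiral VO(acac)2/t-BuOOH then epoxidises the allylic alkene under hydroxyl direction, with the carbinol centre controlling the face, to give 6.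

**Step 4.** The risk is loss of the doubly allylic proton from the opened oxirane, which leads through a cyclohexadienol to an aromatic p-tolyl by-product, or participation of the ring B alkene. The fallback sets out from 6 and comes back at 7, with the alkene masked during the rearrangement. Pyridinium tribromide (CH2Cl2, −20 °C) gives the trans-dibromide (1S)-1-[(1R,6S)-3,4-dibromo-4-methyl-7-oxabicyclo[4.1.0]heptan-1-yl]-2,2-dimethylcyclopentan-1-ol F4. BF3·OEt2 rearranges it to (6S,7S)-9,10-dibromo-7-hydroxy-5,5,9-trimethylspiro[5.5]undecan-1-one F5, which cannot aromatise by simple proton loss. Zn/AcOH then restores the alkene and gives 7.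

## Further compounds

F1 | step 3 | (1S)-1-ethynyl-2,2-dimethylcyclopentyl N-[(1S)-1-phenylethyl]carbamate | O=C(N[C@@H](C)c1ccccc1)O[C@]1(CCCC1(C)C)C#C
F2 | step 3 | (1S)-1-ethynyl-2,2-dimethylcyclopentan-1-ol | O[C@]1(CCCC1(C)C)C#C
F3 | step 3 | (1S)-2,2-dimethyl-1-(4-methylcyclohexa-1,4-dien-1-yl)cyclopentan-1-ol | O[C@]1(CCCC1(C)C)C1=CCC(C)=CC1
F4 | step 4 | (1S)-1-[(1R,6S)-3,4-dibromo-4-methyl-7-oxabicyclo[4.1.0]heptan-1-yl]-2,2-dimethylcyclopentan-1-ol (trans-dibromide) | O[C@]3(CCCC3(C)C)[C@@]12CC(Br)C(C)(Br)C[C@@H]1O2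
F5 | step 4 | (6S,7S)-9,10-dibromo-7-hydroxy-5,5,9-trimethylspiro[5.5]undecan-1-one (trans-dibromide) | O=C1CCCC(C)(C)[C@]12CC(Br)C(C)(Br)C[C@@H]2O
F6 | step 5 | (6S,7S,9R,10S)-9,10-epoxy-7-hydroxy-5,5,9-trimethylspiro[5.5]undecan-1-one | O=C1CCCC(C)(C)[C@]12C[C@@H]3O[C@]3(C)C[C@@H]2O
F7 | step 5 | (6S,7S,9R,10R)-10-bromo-7,9-dihydroxy-5,5,9-trimethylspiro[5.5]undecan-1-one | O=C1CCCC(C)(C)[C@]12C[C@@H](Br)[C@](C)(O)C[C@@H]2O
F8 | step 5 | (1S,3R,4R,6S)-4-bromo-3-hydroxy-3,7,7-trimethyl-11-oxospiro[5.5]undecan-1-yl acetate | O=C1CCCC(C)(C)[C@]12C[C@@H](Br)[C@](C)(O)C[C@@H]2OC(C)=O
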